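**Retrosynthetic overview**

1. 19 ⇐ bis-allyl ether 18 ⇐ diol 17 by acid-catalysed closure of O1–C2 (cation at C2 stabilised by ring B) ⇐ trans-lactone 13 by aryllithium addition and reduction; C2 stays at the carboxyl level until ring B arrives.
2. Lactone 13 ⇐ acyclic ester 9 in one flask: an Ireland–Claisen rearrangement makes C3–C4 (both stereocentres and the E-styryl bond), and the liberated carboxylate then arylates at C8a (O1–C8a).
3. Enabling feature: O1–C2–C3–C4–CH=CH(ring E) is a pent-4-enoic acid retron once C2 is a carboxyl carbon (the exocyclic E double bond at C4 of ring C), and O1 and C4 are ortho neighbours on ring A (C8a/C4a), so the carboxylate oxygen lies six atoms from C8a.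
4. Ester 9 ⇐ acid 2 (ring D) + R-carbinol 8; 8 ⇐ alkyne 4 (ring A) + aldehyde 5 (ring E).
5. Ring order: ring C as δ-lactone (step 5), opened (step 6), closed again as the pyran (step 7); no other ring is formed.

Key step: step 5

Remark (lettering): ring A = benzo ring of the chroman, ring C = pyran ring, ring B = 2,4-dimethoxyphenyl on C2, ring D = 4-hydroxyphenyl of the C3 benzyl group, ring E = 4-hydroxyphenyl of the C4 styryl group; chroman numbering is used throughout.

Remark (assumption): the (−)-3-exo-aminoisoborneol ligands normally direct organozinc reagents to the Si face of aryl aldehydes, which here would give the S carbinol; (+)-MIB is therefore specified in step 3 for the R carbinol.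

**Route**

Step 1
Reactants: 1 3-(4-hydroxyphenyl)propanoic acid
Product: 2 3-[4-(allyloxy)phenyl]propanoic acid
Conditions: allyl bromide (1.1 equiv), NaOH (2.5 equiv), EtOH/H2O, 70 °C; then aq. HCl
Reagents that add atoms: allyl bromide C=CCBr
Why: Williamson ether synthesis on the dianion, in which the phenoxide is far more nucleophilic than the carboxylate.

Step 2
Reactants: 3 2-bromo-4-methoxybenzaldehyde
Product: 4 2-bromo-1-ethynyl-4-methoxybenzene
Conditions: dimethyl (1-diazo-2-oxopropyl)phosphonate, K2CO3, MeOH, 0 °C to rt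
Reagents that add atoms: dimethyl (1-diazo-2-oxopropyl)phosphonate CC(=O)C(=[N+]=[N-])P(=O)(OC)OC
Why: Seyferth–Gilbert homologation with the Ohira–Bestmann reagent converts aryl aldehydes into terminal alkynes under mild carbonate conditions that leave the aryl bromide untouched.

Step 3
Reactants: 4 2-bromo-1-ethynyl-4-methoxybenzene; 5 4-(allyloxy)benzaldehyde
Product: 8 (1R,2E)-1-[4-(allyloxy)phenyl]-3-(2-bromo-4-methoxyphenyl)prop-2-en-1-ol, via alkenylborane 6 (not isolated), via alkenylzinc 7 (not isolated)
Conditions: BH3·SMe2, cyclohexene, toluene, 0 °C (gives Cy2BH); 4, 0 °C to rt; ZnMe2, −78 °C; (+)-MIB [(+)-3-exo-morpholinoisoborneol, 4 mol %], then 5, −20 °C; aq. NH4Cl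
Reagents that add atoms: none
Why: syn hydroboration gives the E-alkenylborane, boron-to-zinc transmetalation gives the alkenylzinc, and the amino-alcohol-catalysed enantioselective 1,2-addition to the aryl aldehyde sets the carbinol centre (R) under ligand control.

Step 4
Reactants: 2 3-[4-(allyloxy)phenyl]propanoic acid; 8 (1R,2E)-1-[4-(allyloxy)phenyl]-3-(2-bromo-4-methoxyphenyl)prop-2-en-1-ol
Product: 9 (1R,2E)-1-[4-(allyloxy)phenyl]-3-(2-bromo-4-methoxyphenyl)prop-2-en-1-yl 3-[4-(allyloxy)phenyl]propanoate
Conditions: DCC, DMAP (10 mol %), CH2Cl2, 0 °C to rt; filtration through Et3N-deactivated silica; used at once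
Reagents that add atoms: none
Why: Steglich esterification acylates the carbinol oxygen under neutral conditions without touching the C–O bond of the ionisable diarylallyl centre, so its configuration is retained.

Step 5
Reactants: 9 (1R,2E)-1-[4-(allyloxy)phenyl]-3-(2-bromo-4-methoxyphenyl)prop-2-en-1-yl 3-[4-(allyloxy)phenyl]propanoate
Product: 13 (3R,4R)-3-[4-(allyloxy)benzyl]-4-{(E)-2-[4-(allyloxy)phenyl]ethenyl}-7-methoxychroman-2-one, via silyl ketene acetal 10 (not isolated), via silyl ester 11 (not isolated), via pentenoic acid 12 (not isolated)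
Conditions: LiN(i-Pr)2 (1.15 equiv), Me3SiCl (1.5 equiv, internal quench), THF, −78 °C, then 45 °C; volatiles removed; CsF (2 equiv), CuI (10 mol %), 1,10-phenanthroline (20 mol %), DMF, 100 °C
Reagents that add atoms: none
Why: Kinetic enolisation in THF with in-situ silylation should give the (E)-ketene acetal 10, which undergoes the Ireland–Claisen [3,3] shift through a chair transition state with ring E equatorial on the carbinol carbon, so the R carbinol configuration is relayed to C4 (R) as the (E)-styryl bond forms, while the ketene acetal geometry sets C3 (R, anti). Fluoride then frees the carboxylate from 11, and ring C closes by intramolecular Ullmann-type C(aryl)–O coupling at C8a (monovalent copper with phenanthroline; six-membered ring, the cleaved C8a–Br bond exocyclic); the closest precedents are Ireland–Claisen rearrangements of 1-arylallyl esters and copper-catalysed lactonisations of 2-halobiaryl carboxylic acids. C4 is thus controlled by 1,3-chirality transfer and C3 by enolate geometry, and any cis lactone should be funnelled to the trans isomer by fluoride/carboxylate-mediated epimerisation at the lactone α-carbon, C4–H being far less acidic. The step needs deprotonation at the ester α-CH2 rather than at the doubly activated carbinol C–H, and a concerted rather than ion-pair rearrangement; the low temperature, the internal Me3SiCl quench and the weakly polar medium are meant to secure both, and the intramolecular setting favours lactone over intermolecular aryl ester formation.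

Step 6
Reactants: 13 (3R,4R)-3-[4-(allyloxy)benzyl]-4-{(E)-2-[4-(allyloxy)phenyl]ethenyl}-7-methoxychroman-2-one; 14 1-bromo-2,4-dimethoxybenzene
Product: 17 (1RS,2R,3R,4E)-2-[4-(allyloxy)benzyl]-5-[4-(allyloxy)phenyl]-1-(2,4-dimethoxyphenyl)-3-(2-hydroxy-4-methoxyphenyl)pent-4-en-1-ol, via aryllithium 15 (not isolated), via hydroxy ketone 16 (not isolated)
Conditions: 14, n-BuLi, THF, −78 °C; 13, −78 to −40 °C; then LiAlH4, −78 to 0 °C; water, aq. potassium sodium tartrate
Reagents that add atoms: none
Why: acyl substitution of the aryl lactone by the aryllithium (phenoxide leaving group) gives the hindered ketone as its lithium phenoxide, which is reduced in situ by hydride before C3 can epimerise; the new carbinol centre forms without control, which is harmless because it is ionised in step 7.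

Step 7
Reactants: 17 (1RS,2R,3R,4E)-2-[4-(allyloxy)benzyl]-5-[4-(allyloxy)phenyl]-1-(2,4-dimethoxyphenyl)-3-(2-hydroxy-4-methoxyphenyl)pent-4-en-1-ol
Product: 18 (2R,3R,4R)-3-[4-(allyloxy)benzyl]-4-{(E)-2-[4-(allyloxy)phenyl]ethenyl}-2-(2,4-dimethoxyphenyl)-7-methoxychroman
Conditions: PPTS (10 mol %), 4 Å molecular sieves, CH2Cl2, 0 °C to rt
Reagents that add atoms: none
Why: SN1 cyclodehydration as in classical flavan syntheses: both carbinol epimers ionise to the same 2,4-dimethoxybenzylic cation, and the phenol oxygen O1 closes the six-membered ring through a chair-like transition state with the C3 and C4 substituents equatorial, which should give the all-trans (2R) isomer, also the thermodynamic one if the closure is reversible.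

Step 8
Reactants: 18 (2R,3R,4R)-3-[4-(allyloxy)benzyl]-4-{(E)-2-[4-(allyloxy)phenyl]ethenyl}-2-(2,4-dimethoxyphenyl)-7-methoxychroman
Product: 19 caraganin C, (2R,3R,4R)-2-(2,4-dimethoxyphenyl)-3-(4-hydroxybenzyl)-4-[(E)-2-(4-hydroxyphenyl)ethenyl]-7-methoxychroman
Conditions: Pd(PPh3)4 (5 mol %), morpholine, THF, rt
Reagents that add atoms: none
Why: Tsuji–Trost-type deallylation: zerovalent palladium ionises both aryl allyl ethers to π-allyl complexes that morpholine intercepts, under neutral conditions that leave the stereocentres, the methyl ethers and the styrene untouched.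

**Compound list**

1 | 3-(4-hydroxyphenyl)propanoic acid | OC(=O)CCc1ccc(O)cc1 | starting material
2 | 3-[4-(allyloxy)phenyl]propanoic acid | C=CCOc1ccc(CCC(=O)O)cc1 | intermediate
3 | 2-bromo-4-methoxybenzaldehyde | COc1ccc(C=O)c(Br)c1 | starting material
4 | 2-bromo-1-ethynyl-4-methoxybenzene | COc1ccc(C#C)c(Br)c1 | intermediate
5 | 4-(allyloxy)benzaldehyde | C=CCOc1ccc(C=O)cc1 | starting material
6 | [(E)-2-(2-bromo-4-methoxyphenyl)ethenyl]dicyclohexylborane | COc1ccc(/C=C/B(C2CCCCC2)C2CCCCC2)c(Br)c1 | intermediate (not isolated)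
7 | [(E)-2-(2-bromo-4-methoxyphenyl)ethenyl](methyl)zinc | COc1ccc(/C=C/[Zn]C)c(Br)c1 | intermediate (not isolated)
8 | (1R,2E)-1-[4-(allyloxy)phenyl]-3-(2-bromo-4-methoxyphenyl)prop-2-en-1-ol | O[C@H](/C=C/c1ccc(OC)cc1Br)c1ccc(OCC=C)cc1 | intermediate
9 | (1R,2E)-1-[4-(allyloxy)phenyl]-3-(2-bromo-4-methoxyphenyl)prop-2-en-1-yl 3-[4-(allyloxy)phenyl]propanoate | C=CCOc1ccc(CCC(=O)O[C@H](/C=C/c2ccc(OC)cc2Br)c2ccc(OCC=C)cc2)cc1 | intermediate
10 | (E)-trimethylsilyl ketene acetal of 9 (ring D CH2 cis to the allylic oxygen) | C=CCOc1ccc(C/C=C(/O[Si](C)(C)C)O[C@H](/C=C/c2ccc(OC)cc2Br)c2ccc(OCC=C)cc2)cc1 | intermediate (not isolated)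
11 | trimethylsilyl (2R,3R,4E)-2-[4-(allyloxy)benzyl]-5-[4-(allyloxy)phenyl]-3-(2-bromo-4-methoxyphenyl)pent-4-enoate | C[Si](C)(C)OC(=O)[C@H](Cc1ccc(OCC=C)cc1)[C@H](c1ccc(OC)cc1Br)/C=C/c1ccc(OCC=C)cc1 | intermediate (not isolated)
12 | (2R,3R,4E)-2-[4-(allyloxy)benzyl]-5-[4-(allyloxy)phenyl]-3-(2-bromo-4-methoxyphenyl)pent-4-enoic acid (present as its caesium salt) | OC(=O)[C@H](Cc1ccc(OCC=C)cc1)[C@H](c1ccc(OC)cc1Br)/C=C/c1ccc(OCC=C)cc1 | intermediate (not isolated)
13 | (3R,4R)-3-[4-(allyloxy)benzyl]-4-{(E)-2-[4-(allyloxy)phenyl]ethenyl}-7-methoxychroman-2-one | COc1ccc2c(c1)OC(=O)[C@H](Cc1ccc(OCC=C)cc1)[C@H]2/C=C/c1ccc(OCC=C)cc1 | intermediate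
14 | 1-bromo-2,4-dimethoxybenzene | COc1ccc(Br)c(OC)c1 | starting material
15 | 2,4-dimethoxyphenyllithium | COc1ccc([Li])c(OC)c1 | intermediate (not isolated)
16 | (2R,3R,4E)-2-[4-(allyloxy)benzyl]-5-[4-(allyloxy)phenyl]-1-(2,4-dimethoxyphenyl)-3-(2-hydroxy-4-methoxyphenyl)pent-4-en-1-one | O=C(c1ccc(OC)cc1OC)[C@H](Cc1ccc(OCC=C)cc1)[C@H](c1ccc(OC)cc1O)/C=C/c1ccc(OCC=C)cc1 | intermediate (not isolated)
17 | (1RS,2R,3R,4E)-2-[4-(allyloxy)benzyl]-5-[4-(allyloxy)phenyl]-1-(2,4-dimethoxyphenyl)-3-(2-hydroxy-4-methoxyphenyl)pent-4-en-1-ol (both C1 epimers) | OC(c1ccc(OC)cc1OC)[C@H](Cc1ccc(OCC=C)cc1)[C@H](c1ccc(OC)cc1O)/C=C/c1ccc(OCC=C)cc1 | intermediate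
18 | (2R,3R,4R)-3-[4-(allyloxy)benzyl]-4-{(E)-2-[4-(allyloxy)phenyl]ethenyl}-2-(2,4-dimethoxyphenyl)-7-methoxychroman | COc1ccc2c(c1)O[C@@H](c1ccc(OC)cc1OC)[C@H](Cc1ccc(OCC=C)cc1)[C@H]2/C=C/c1ccc(OCC=C)cc1 | intermediate
19 | caraganin C, (2R,3R,4R)-2-(2,4-dimethoxyphenyl)-3-(4-hydroxybenzyl)-4-[(E)-2-(4-hydroxyphenyl)ethenyl]-7-methoxychroman | COc1ccc2c(c1)O[C@@H](c1ccc(OC)cc1OC)[C@H](Cc1ccc(O)cc1)[C@H]2/C=C/c1ccc(O)cc1 | target

**Step count and risks**

Total step count: 8. Longest linear sequence: 7 steps (3 → 4 → 8 → 9 → 13 → 17 → 18 → 19; steps 2 to 8).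

Steps most likely to fail:

1. Step 5. The bis(para-alkoxyaryl)allyl system may ionise to an ion pair before or during the rearrangement, which would cost chirality transfer and regiochemistry. The copper-mediated C–O coupling at the ortho-substituted bromide may also stall, and prolonged heating could let the styryl double bond migrate. Fallback: setting out from ester 9, the rearrangement is run alone (same enolisation, aqueous work-up) and acid 12 is isolated. The ring closure is then moved from the thermal copper cycle to a room-temperature nickel/photoredox carboxylate O-arylation (NiBr2·glyme, 4,4'-di-tert-butyl-2,2'-bipyridine, Ir(ppy)3 [tris(2-phenylpyridinato)iridium], Cs2CO3, DMF, blue light), a mechanistically distinct C–O reductive elimination that needs no heating. The route is rejoined at lactone 13, and a cis/trans mixture would be equilibrated to trans with DBU; no compound outside the list is made (F0).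

2. Step 3. Facial selectivity in the transfer of an aryl-substituted alkenylzinc reagent may be insufficient, and methyl transfer may compete. Fallback: setting out from aldehyde 3, a Claisen–Schmidt condensation (NaOH, EtOH) with 1-[4-(allyloxy)phenyl]ethanone F1 (from 4'-hydroxyacetophenone, allyl bromide, K2CO3, acetone) gives the chalcone (E)-1-[4-(allyloxy)phenyl]-3-(2-bromo-4-methoxyphenyl)prop-2-en-1-one F2. F2 is reduced 1,2 by a Corey–Bakshi–Shibata reduction (2-methyl-CBS-oxazaborolidine, catecholborane, toluene, −78 °C); the catalyst antipode is chosen to deliver the R carbinol, and the configuration of the carbinol centre would be confirmed by Mosher (MTPA) ester analysis. The route is rejoined at carbinol 8.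

3. Step 6. A second aryllithium may add to the ketone released on collapse of the tetrahedral intermediate, or the lactone may be enolised instead (C3 epimerisation, ketene formation). Fallback: setting out from lactone 13, aminolysis with MeNH(OMe)·HCl and i-PrMgCl (THF, −20 °C) opens the ring to the Weinreb amide (2R,3R,4E)-2-[4-(allyloxy)benzyl]-5-[4-(allyloxy)phenyl]-3-(2-hydroxy-4-methoxyphenyl)-N-methoxy-N-methylpent-4-enamide F3. Its stable chelated adduct with aryllithium 15 (2.2 equiv, −78 °C) cannot over-add and gives ketone 16 after a cold acetic acid quench. Reduction with LiAlH4 at −78 °C rejoins the route at diol 17.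

**Further compounds**

F0 | step 5 | none | none
F1 | step 3 | 1-[4-(allyloxy)phenyl]ethanone | CC(=O)c1ccc(OCC=C)cc1
F2 | step 3 | (E)-1-[4-(allyloxy)phenyl]-3-(2-bromo-4-methoxyphenyl)prop-2-en-1-one | C=CCOc1ccc(C(=O)/C=C/c2ccc(OC)cc2Br)cc1
F3 | step 6 | (2R,3R,4E)-2-[4-(allyloxy)benzyl]-5-[4-(allyloxy)phenyl]-3-(2-hydroxy-4-methoxyphenyl)-N-methoxy-N-methylpent-4-enamide | CON(C)C(=O)[C@H](Cc1ccc(OCC=C)cc1)[C@H](c1ccc(OC)cc1O)/C=C/c1ccc(OCC=C)cc1
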